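**Plan**
1. Numbering: the target is treated as a 3a,4,5,7a-tetrahydro-1H-indene with C1 CHMe, C2 =CH, C3 =C(Et), C3a, C4 C(Me)CO2H, C5 C(Me)(dienyl), C6 =CH, C7 =C(Me), C7a. Retrosynthetic cuts in order: the ester O–CH3; SO2 is put back between C2 and C3, so the cyclopentene becomes a trans-fused thiane 1,1-dioxide; C3a–C7a and C4–C5 (retro-Diels–Alder of the cyclohexene); then the enoate C=C (future C3a/C4), the four C=C bonds of the tetraene (Wittig/HWE) and the S–C3 bond.
2. Enabling feature: the five-membered ring holds a single C=C (C2=C3). Both of its carbons are flanked by sp3 CH groups (C1, C3a) and carry only H and Et, which is the exact retron of a Ramberg–Bäcklund SO2 extrusion from a six-membered C5S ring. The inserted S, C2, C1 with its methyl group, and C7a are the S–CH2–CH(CH3)–C(=O) chain of (S)-3-(acetylthio)-2-methylpropanoic acid, the cheap captopril side-chain acid.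
3. Forward order: thioether union, then aldehyde, then three formyl-ylide Wittig homologations and one HWE to the phenyl tetraene, then the dienophile by reduction/Wittig, then the sulfone. One intramolecular Diels–Alder reaction closes the cyclohexene and the thiane together, the thiane is contracted to the cyclopentene, and the ester is cleaved.
4. Stereochemistry: C1 comes from the chiral pool. C7a, C3a, C4 and C5 are set together in the Diels–Alder step by the all-E geometry, the endo chair transition state and A1,3 strain at both allylic tether carbons. The sulfur-bearing helper centre (SN2 inversion of methyl (R)-2-bromobutanoate) reinforces this and is erased in the contraction.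

Key step: step 11

Assumption: methyl (R)-2-bromobutanoate is taken as a catalogue compound (otherwise one Fischer esterification of (R)-2-bromobutanoic acid); the centre it creates is only a helper, so partial erosion there before step 10 would cost material but not change the stereochemical outcome.

Step 1
Reactants: 1 (S)-3-(acetylthio)-2-methylpropanoic acid; 2 methyl (R)-2-bromobutanoate
Product: 4 (2S)-3-{[(2S)-1-methoxy-1-oxobutan-2-yl]sulfanyl}-2-methylpropanoic acid, via (S)-2-methyl-3-sulfanylpropanoic acid (as disodium salt) 3 (not isolated)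
Conditions: NaOMe (2.05 equiv), degassed MeOH, 0 °C; then 2, 0 °C to rt; 1 M HCl
Reagents that add atoms: none
Why: Methoxide S-deacetylation followed by SN2 thioetherification, in which the soft thiolate displaces the secondary α-bromo ester with inversion and so sets the helper centre as (S), while the methyl-bearing centre of 1 is untouched because no base stronger than thiolate or carboxylate remains.

Step 2
Reactants: 4 sulfide acid
Product: 5 methyl (2S)-2-{[(2S)-3-hydroxy-2-methylpropyl]sulfanyl}butanoate
Conditions: BH3·THF, THF, 0 °C to rt; MeOH, then H2O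
Reagents that add atoms: none
Why: Chemoselective borane reduction of a carboxylic acid (via the acyloxyborane) in the presence of a methyl ester and a dialkyl sulfide, with no stereocentre involved.

Step 3
Reactants: 5 hydroxy sulfide
Product: 6 methyl (2S)-2-{[(2S)-2-methyl-3-oxopropyl]sulfanyl}butanoate
Conditions: Dess–Martin periodinane, CH2Cl2, 0 °C to rt
Reagents that add atoms: none
Why: Dess–Martin oxidation, whose non-basic medium tolerates the sulfide and avoids enolisation or β-elimination of the α-methyl-β-thio aldehyde.

Step 4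
Reactants: 6 aldehyde; 7 2-(triphenylphosphoranylidene)propanal
Product: 8 methyl (2S)-2-{[(2S,3E)-2,4-dimethyl-5-oxopent-3-en-1-yl]sulfanyl}butanoate
Conditions: toluene, 80 °C
Reagents that add atoms: none
Why: Wittig olefination with a stabilised formyl ylide should give the (E)-2-methylenal directly at the aldehyde oxidation level, and the ylide is too weak a base to epimerise the α-centre or expel thiolate.

Step 5
Reactants: 8 enal; 7 2-(triphenylphosphoranylidene)propanal
Product: 9 methyl (2S)-2-{[(2S,3E,5E)-2,4,6-trimethyl-7-oxohepta-3,5-dien-1-yl]sulfanyl}butanoate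
Conditions: toluene, 110 °C
Reagents that add atoms: none
Why: Second Wittig homologation with the same stabilised ylide, E-selective as usual for stabilised ylides, with the product dienal less electrophilic than 8 so that over-homologation stays minor.

Step 6
Reactants: 9 dienal; 7 2-(triphenylphosphoranylidene)propanal
Product: 10 methyl (2S)-2-{[(2S,3E,5E,7E)-2,4,6,8-tetramethyl-9-oxonona-3,5,7-trien-1-yl]sulfanyl}butanoate
Conditions: toluene, 110 °C
Reagents that add atoms: none
Why: Third Wittig homologation of the same type, which completes the 1,3-dimethyl-branched all-E polyenal.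

Step 7
Reactants: 10 trienal; 11 diethyl benzylphosphonate
Product: 12 methyl (2S)-2-{[(2S,3E,5E,7E,9E)-2,4,6,8-tetramethyl-10-phenyldeca-3,5,7,9-tetraen-1-yl]sulfanyl}butanoate
Conditions: 11, LiHMDS (1.0 equiv), THF, −78 °C; then 10, −78 to 0 °C
Reagents that add atoms: none
Why: Horner–Wadsworth–Emmons olefination with a benzylic phosphonate anion is reliably E-selective, and the preformed anion used without excess adds to the aldehyde faster than it deprotonates the α-thio ester.

Step 8
Reactants: 12 tetraene ester; 13 methyl 2-(triphenylphosphoranylidene)propanoate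
Product: 15 methyl (2E,4S)-2-methyl-4-{[(2S,3E,5E,7E,9E)-2,4,6,8-tetramethyl-10-phenyldeca-3,5,7,9-tetraen-1-yl]sulfanyl}hex-2-enoate, via (2S)-2-{[(2S,3E,5E,7E,9E)-2,4,6,8-tetramethyl-10-phenyldeca-3,5,7,9-tetraen-1-yl]sulfanyl}butanal 14 (not isolated)
Conditions: DIBAL-H (1.1 equiv), CH2Cl2, −78 °C; MeOH quench; then 13, −78 °C to rt; aq. potassium sodium tartrate
Reagents that add atoms: none
Why: One-pot partial ester reduction and Wittig olefination, a sequence established for configurationally labile α-heteroatom aldehydes, traps 14 as it is released and gives the (E)-2-methylenoate expected from a stabilised ylide.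

Step 9
Reactants: 15 sulfide
Product: 16 methyl (2E,4S)-2-methyl-4-{[(2S,3E,5E,7E,9E)-2,4,6,8-tetramethyl-10-phenyldeca-3,5,7,9-tetraen-1-yl]sulfonyl}hex-2-enoate
Conditions: (NH4)6Mo7O24·4H2O (10 mol %), 30 % H2O2, EtOH, 0 °C to rt, dark
Reagents that add atoms: hydrogen peroxide, OO
Why: Molybdate-catalysed peroxide oxidation of a sulfide to the sulfone, in which the electrophilic peroxomolybdate attacks nucleophilic sulfur much faster than unfunctionalised C=C bonds, under near-neutral conditions that leave the acidic α-sulfonyl centre alone.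

Step 10
Reactants: 16 sulfone
Product: 17 methyl (1S,4S,4aS,7S,8R,8aS)-1-ethyl-4,5,7,8-tetramethyl-7-[(1E,3E)-2-methyl-4-phenylbuta-1,3-dien-1-yl]-2,2-dioxo-3,4,4a,7,8,8a-hexahydro-1H-isothiochromene-8-carboxylate (trans-fused, 1-Et and 4-Me equatorial)
Conditions: toluene (5 mM), BHT, 120 °C, sealed tube, dark
Reagents that add atoms: none
Why: Thermal type-1 intramolecular Diels–Alder reaction of a 1,7,9-decatriene-type sulfone, in which only the diene unit next to the four-atom tether (future C4a–C7) can reach the (E)-2-methylenoate; the endo chair transition state and the all-E geometry fix C4a, C7, C8 and C8a relative to each other, the in-plane allylic hydrogens at C4 and C1 (A1,3 strain against the cis methyl groups on C5 and C8) direct addition anti to the C4 methyl group and penalise both cis-fused alternatives, which would put a tether bond in that position, and the sulfonyl group activates the dienophile inductively.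

Step 11
Reactants: 17 trans-fused thiane 1,1-dioxide
Product: 20 methyl (1R,3aR,4R,5S,7aS)-3-ethyl-1,4,5,7-tetramethyl-5-[(1E,3E)-2-methyl-4-phenylbuta-1,3-dien-1-yl]-3a,4,5,7a-tetrahydro-1H-indene-4-carboxylate, via the equatorial (3R)-3-bromo derivative of 17 18 (not isolated), via the thiirane 1,1-dioxide fused across the new C2–C3 bond of the hydrindene 19 (not isolated)
Conditions: KOH/Al2O3, BrCl2C–CCl2Br, t-BuOH–THF, 0 °C to rt
Reagents that add atoms: none
Why: Ramberg–Bäcklund reaction in its one-pot halogenative form: KOH reversibly deprotonates an α-sulfonyl carbon, the carbanion takes Br+ from BrCl2C–CCl2Br (which collapses to Cl2C=CCl2 and bromide, so no carbene is released that could add to the four C=C bonds), deprotonation at the other α-carbon is followed by 1,3-displacement of bromide to episulfone 19, and 19 loses SO2 cheletropically to leave the alkene. The closest precedent is the contraction of thiane 1,1-dioxides to cyclopentenes, and of thiolane dioxides to cyclobutenes, under conditions of this kind. The only ring closure is the 3-exo-tet closure of the thiirane dioxide, which makes the new C–C bond and thereby turns the six-membered C5S ring into the five-membered carbocycle; in the chair the equatorial C–Br bond and the equatorial carbanion lobe already stand in the W arrangement this displacement needs. No stereocentre is created: helper centre C1 of 17 becomes sp2, while C4, C4a, C7, C8 and C8a carry no acidic hydrogen and are kept, so the trans fusion set in the unstrained thiadecalin passes into the more strained trans-hydrindadiene, with loss of SO2 and relief of the peri Et/CO2Me contact as driving force. Regioselectivity of halogenation is not needed, because either α-bromide leads to the same episulfone and the double bond can only appear between the two carbons that held sulfur, that is as C(Et)=CH. Chemoselectivity rests on the α-sulfonyl C–H bonds being the only acidic ones and on the methyl ester, flanked by two quaternary carbons, being inert to KOH in t-BuOH.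

Step 12
Reactants: 20 methyl ester
Product: 21 zyggomphic acid B, (1R,3aR,4R,5S,7aS)-3-ethyl-1,4,5,7-tetramethyl-5-[(1E,3E)-2-methyl-4-phenylbuta-1,3-dien-1-yl]-3a,4,5,7a-tetrahydro-1H-indene-4-carboxylic acid
Conditions: NaSEt, DMF, 90 °C; cold 1 M HCl
Reagents that add atoms: none
Why: SN2 (alkyl–oxygen) dealkylation of a methyl ester by thiolate attacks the unhindered O–CH3 carbon rather than the blocked carbonyl group, is established for very hindered esters, and touches neither the alkenes nor any stereocentre.

**Compound list**
1 | (S)-3-(acetylthio)-2-methylpropanoic acid | CC(=O)SC[C@@H](C)C(=O)O | starting material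
2 | methyl (R)-2-bromobutanoate | CC[C@@H](Br)C(=O)OC | starting material
3 | (S)-2-methyl-3-sulfanylpropanoic acid (present as disodium salt) | SC[C@@H](C)C(=O)O | intermediate
4 | (2S)-3-{[(2S)-1-methoxy-1-oxobutan-2-yl]sulfanyl}-2-methylpropanoic acid | CC[C@H](SC[C@@H](C)C(=O)O)C(=O)OC | intermediate
5 | methyl (2S)-2-{[(2S)-3-hydroxy-2-methylpropyl]sulfanyl}butanoate | CC[C@H](SC[C@@H](C)CO)C(=O)OC | intermediate
6 | methyl (2S)-2-{[(2S)-2-methyl-3-oxopropyl]sulfanyl}butanoate | CC[C@H](SC[C@@H](C)C=O)C(=O)OC | intermediate
7 | 2-(triphenylphosphoranylidene)propanal | CC(C=O)=P(c1ccccc1)(c1ccccc1)c1ccccc1 | starting material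
8 | methyl (2S)-2-{[(2S,3E)-2,4-dimethyl-5-oxopent-3-en-1-yl]sulfanyl}butanoate | CC[C@H](SC[C@@H](C)/C=C(\C)C=O)C(=O)OC | intermediate
9 | methyl (2S)-2-{[(2S,3E,5E)-2,4,6-trimethyl-7-oxohepta-3,5-dien-1-yl]sulfanyl}butanoate | CC[C@H](SC[C@@H](C)/C=C(C)/C=C(\C)C=O)C(=O)OC | intermediate
10 | methyl (2S)-2-{[(2S,3E,5E,7E)-2,4,6,8-tetramethyl-9-oxonona-3,5,7-trien-1-yl]sulfanyl}butanoate | CC[C@H](SC[C@@H](C)/C=C(C)/C=C(C)/C=C(\C)C=O)C(=O)OC | intermediate
11 | diethyl benzylphosphonate | CCOP(=O)(Cc1ccccc1)OCC | starting material
12 | methyl (2S)-2-{[(2S,3E,5E,7E,9E)-2,4,6,8-tetramethyl-10-phenyldeca-3,5,7,9-tetraen-1-yl]sulfanyl}butanoate | CC[C@H](SC[C@@H](C)/C=C(C)/C=C(C)/C=C(C)/C=C/c1ccccc1)C(=O)OC | intermediate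
13 | methyl 2-(triphenylphosphoranylidene)propanoate | COC(=O)C(C)=P(c1ccccc1)(c1ccccc1)c1ccccc1 | starting material
14 | (2S)-2-{[(2S,3E,5E,7E,9E)-2,4,6,8-tetramethyl-10-phenyldeca-3,5,7,9-tetraen-1-yl]sulfanyl}butanal | CC[C@H](SC[C@@H](C)/C=C(C)/C=C(C)/C=C(C)/C=C/c1ccccc1)C=O | intermediate
15 | methyl (2E,4S)-2-methyl-4-{[(2S,3E,5E,7E,9E)-2,4,6,8-tetramethyl-10-phenyldeca-3,5,7,9-tetraen-1-yl]sulfanyl}hex-2-enoate | CC[C@H](SC[C@@H](C)/C=C(C)/C=C(C)/C=C(C)/C=C/c1ccccc1)/C=C(\C)C(=O)OC | intermediate
16 | methyl (2E,4S)-2-methyl-4-{[(2S,3E,5E,7E,9E)-2,4,6,8-tetramethyl-10-phenyldeca-3,5,7,9-tetraen-1-yl]sulfonyl}hex-2-enoate | CC[C@H](S(=O)(=O)C[C@@H](C)/C=C(C)/C=C(C)/C=C(C)/C=C/c1ccccc1)/C=C(\C)C(=O)OC | intermediate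
17 | methyl (1S,4S,4aS,7S,8R,8aS)-1-ethyl-4,5,7,8-tetramethyl-7-[(1E,3E)-2-methyl-4-phenylbuta-1,3-dien-1-yl]-2,2-dioxo-3,4,4a,7,8,8a-hexahydro-1H-isothiochromene-8-carboxylate | CC[C@@H]1S(=O)(=O)C[C@@H](C)[C@@H]2C(C)=C[C@](C)(/C=C(C)/C=C/c3ccccc3)[C@](C)(C(=O)OC)[C@@H]12 | intermediate
18 | (3R)-3-bromo derivative of 17 (equatorial bromide) | CC[C@@H]1S(=O)(=O)[C@H](Br)[C@@H](C)[C@@H]2C(C)=C[C@](C)(/C=C(C)/C=C/c3ccccc3)[C@](C)(C(=O)OC)[C@@H]12 | intermediate
19 | episulfone: thiirane 1,1-dioxide fused across C2–C3 of the hydrindene, sulfur anti to the ethyl group | CC[C@@]12S(=O)(=O)[C@@H]1[C@@H](C)[C@@H]3C(C)=C[C@](C)(/C=C(C)/C=C/c4ccccc4)[C@](C)(C(=O)OC)[C@@H]23 | intermediate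
20 | zyggomphic acid B methyl ester | CCC1=C[C@@H](C)[C@@H]2C(C)=C[C@](C)(/C=C(C)/C=C/c3ccccc3)[C@](C)(C(=O)OC)[C@@H]12 | intermediate
21 | zyggomphic acid B | CCC1=C[C@@H](C)[C@@H]2C(C)=C[C@](C)(/C=C(C)/C=C/c3ccccc3)[C@](C)(C(=O)O)[C@@H]12 | target

**Step count and risks**

Total step count: 12. Longest linear sequence: 12 (1 to 21).

Steps most likely to fail:

Step 10. The cycloaddition has to join two fully substituted carbons. It may therefore be so slow that E/Z scrambling or a [1,5]-hydrogen shift of the tetraene, or deconjugation of the acidic γ-sulfonyl enoate, overtakes it, and endo/exo discrimination may also be insufficient. The fallback raises the reactivity of the dienophile by changing its oxidation level.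
- It sets out from 12. The reduction/olefination of step 8 is run through 14 with ylide 7 instead of 13 (40–60 °C) to give the enal sulfide F1.
- An enal has a lower LUMO and accepts Lewis acid catalysis, so F1 should cyclise as the sulfide with Me2AlCl (2 equiv, CH2Cl2, −40 °C) or on mild heating to the trans-fused sulfide aldehyde F2.
- Molybdate/H2O2 oxidation gives the sulfone aldehyde F3.
- Pinnick oxidation (NaClO2, NaH2PO4, 2-methyl-2-butene) gives the sulfone acid F4.
- Methylation with TMSCHN2 comes back to the route at 17.

Step 11. Multiple bromination at the CH2 group, a sluggish 1,3-displacement in the conformationally locked chair, or attack of the bromine donor on the diene could divert the contraction. The fallback forms the C–C bond oxidatively instead of by displacement. It sets out from 17. Double deprotonation (n-BuLi, 2.2 equiv, THF, −78 °C; the ester is shielded by two quaternary carbons) gives the α,α′-dilithio sulfone F5. One-electron oxidation with anhydrous CuCl2, a known coupling of sulfone α,α′-dianions, joins the two carbanion carbons to episulfone 19. Loss of SO2 then comes back to the route at 20.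

Step 9. Epoxidation or oxidative degradation of the electron-rich tetraene, or a [2,3]-shift at the allylic sulfoxide stage, may compete with sulfone formation. The fallback changes the order of events. It sets out from 15, which is heated (toluene, BHT, 130–140 °C) so that the Diels–Alder reaction takes place on the sulfide and gives the trans-fused sulfide ester F6. In F6 the sulfide is no longer allylic and only a diene is left of the polyene. Molybdate/H2O2 oxidation of F6 comes back to the route at 17.

**Further compounds**
F1 | step 10 | (2E,4S)-2-methyl-4-{[(2S,3E,5E,7E,9E)-2,4,6,8-tetramethyl-10-phenyldeca-3,5,7,9-tetraen-1-yl]sulfanyl}hex-2-enal | CC[C@H](SC[C@@H](C)/C=C(C)/C=C(C)/C=C(C)/C=C/c1ccccc1)/C=C(\C)C=O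
F2 | step 10 | (1S,4S,4aS,7S,8R,8aS)-1-ethyl-4,5,7,8-tetramethyl-7-[(1E,3E)-2-methyl-4-phenylbuta-1,3-dien-1-yl]-3,4,4a,7,8,8a-hexahydro-1H-isothiochromene-8-carbaldehyde | CC[C@@H]1SC[C@@H](C)[C@@H]2C(C)=C[C@](C)(/C=C(C)/C=C/c3ccccc3)[C@](C)(C=O)[C@@H]12
F3 | step 10 | 2,2-dioxide of F2 | CC[C@@H]1S(=O)(=O)C[C@@H](C)[C@@H]2C(C)=C[C@](C)(/C=C(C)/C=C/c3ccccc3)[C@](C)(C=O)[C@@H]12
F4 | step 10 | carboxylic acid corresponding to 17 | CC[C@@H]1S(=O)(=O)C[C@@H](C)[C@@H]2C(C)=C[C@](C)(/C=C(C)/C=C/c3ccccc3)[C@](C)(C(=O)O)[C@@H]12
F5 | step 11 | 1,3-dilithio derivative of 17 | CCC1([Li])S(=O)(=O)C([Li])[C@@H](C)[C@@H]2C(C)=C[C@](C)(/C=C(C)/C=C/c3ccccc3)[C@](C)(C(=O)OC)[C@@H]12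
F6 | step 9 | sulfide corresponding to 17 | CC[C@@H]1SC[C@@H](C)[C@@H]2C(C)=C[C@](C)(/C=C(C)/C=C/c3ccccc3)[C@](C)(C(=O)OC)[C@@H]12
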